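**Plan**

- Retrosynthesis: the C16–O ester bond between the two labdane halves is cut first, then both C12=C13 alkenes (aldol condensation with a C4 lactone in the alcohol half, Horner–Wadsworth–Emmons olefination with a C4 phosphonate in the acid half). Both halves then come from one aldehyde, 13,14,15,16-tetranorlabd-8(17)-en-12-al (21).
- 21 is traced back (C8=C17 by methylenation, C12 by one-carbon homologation at C11) to a bicyclic aldehyde. In each trans-decalin the quaternary C10 with its methyl lies between C9, which carries C11, and the ring-fusion carbon C5. Ring B (C5–C10) is therefore the Diels–Alder adduct of an E β-methyl enal C11(=O)–C9=C10 and a 1-silyloxydiene C5=C6–C7=C8 joined by the chain C1–C4 (the later ring A); the bonds cut are C5–C10 and C8–C9.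
- Forward: the open-chain trienal 13 is built by Wittig olefination, B-alkyl Suzuki coupling and dienol silylation; rings A and B close together in step 8. C6=C7 is then hydrogenated, C12 added and the C8 oxygen turned into C8=CH2. Aldehyde 21 is used twice, the halves are esterified and the C15 aldehyde is unmasked last.
- Stereochemistry: C5, C9 and C10 of both decalins come from the chiral Lewis acid, the E enal and E,E diene geometry and the endo transition state of step 8 (C8 is a temporary centre). C14 comes from (R)-3-hydroxy-γ-butyrolactone. Both 12E alkenes come from thermodynamically controlled elimination and olefination.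
- Labdane numbering is used throughout: C1–C10 form the trans-decalin (5α-H, 9α-H, 10β-CH3), C18/C19 are the methyls on C4, C20 the methyl on C10, C11–C16 the chain on C9, C17 the carbon on C8.

Key step: step 8

Assumption: one enantiomer of the oxazaborolidinium (from α,α-diphenylprolinol) is taken to leave the C9 Si/C10 Re face of the bound enal open; which one does so is to be established from the cycloadduct on the first run.

**Route**

Step 1
Reactants: 1 2,2-dimethylpent-4-enal; 2 [2-(1,3-dioxolan-2-yl)ethyl]triphenylphosphonium bromide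
Product: 4 2-[(2Z)-4,4-dimethylhepta-2,6-dien-1-yl]-1,3-dioxolane, via phosphorus ylide 3 (not isolated)
Conditions: 2, KN(SiMe3)2, THF, −78 → 0 °C; then 1, −78 °C → rt
Reagents that add atoms: none
Why: Wittig olefination of a non-enolisable α-quaternary aldehyde by a non-stabilised ylide is reliable and Z-selective, and the alkene geometry does not matter because step 4 moves this double bond.

Step 2
Reactants: 5 ethyl acetoacetate
Product: 6 ethyl (2E)-3-{[(trifluoromethyl)sulfonyl]oxy}but-2-enoate
Conditions: Tf2O, aq. Me4NOH, hexane, 5 °C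
Reagents that add atoms: triflic anhydride, O=S(=O)(OS(=O)(=O)C(F)(F)F)C(F)(F)F
Why: O-triflation of the β-keto ester enolate; with the non-chelating tetramethylammonium counter-ion the extended enolate is trapped as the E enol triflate (triflate trans to the ester), the geometry needed for the later C9=C10 alkene.

Step 3
Reactants: 4 2-[(2Z)-4,4-dimethylhepta-2,6-dien-1-yl]-1,3-dioxolane; 6 ethyl (2E)-3-{[(trifluoromethyl)sulfonyl]oxy}but-2-enoate
Product: 8 ethyl (2E,8Z)-10-(1,3-dioxolan-2-yl)-3,7,7-trimethyldeca-2,8-dienoate, via B-alkyl-9-BBN borane 7 (not isolated)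
Conditions: 9-BBN-H, THF, 0 °C → rt; then 6, PdCl2(dppf) (5 mol %), K3PO4, THF/DMF/H2O, rt → 50 °C
Reagents that add atoms: none
Why: 9-BBN hydroborates only the unhindered terminal alkene (boron on C1), and the B-alkyl Suzuki–Miyaura coupling, through oxidative addition of the enol triflate to zerovalent palladium and reductive elimination, retains the alkene geometry, so the C1–C10 bond forms with the chain trans to the ester (2E).

Step 4
Reactants: 8 ethyl (2E,8Z)-10-(1,3-dioxolan-2-yl)-3,7,7-trimethyldeca-2,8-dienoate
Product: 10 ethyl (2E,9E)-3,7,7-trimethyl-11-oxoundeca-2,9-dienoate, via deconjugated aldehyde 9 (not isolated)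
Conditions: 1 M HCl, THF, rt; then DBU (0.1 equiv), CH2Cl2, 0 °C → rt
Reagents that add atoms: water, O
Why: acetal hydrolysis frees the β,γ-unsaturated aldehyde and base-catalysed isomerisation through the dienolate moves the double bond into conjugation, giving the thermodynamically favoured E enal whose C5 methylene supplies the γ-hydrogens for step 5.

Step 5
Reactants: 10 ethyl (2E,9E)-3,7,7-trimethyl-11-oxoundeca-2,9-dienoate
Product: 11 ethyl (2E,8E,10E)-11-[(tert-butyldimethylsilyl)oxy]-3,7,7-trimethylundeca-2,8,10-trienoate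
Conditions: TBSOTf, Et3N, Et2O, 0 °C → rt
Reagents that add atoms: tert-butyldimethylsilyl triflate, CC(C)(C)[Si](C)(C)OS(=O)(=O)C(F)(F)F
Why: soft enolisation, that is O-silylation of the s-trans enal followed by γ-deprotonation at the C5 methylene, gives the 1-silyloxy-1,3-diene, expected mainly as the E,E isomer, while the ester is not enolised under these conditions.

Step 6
Reactants: 11 ethyl (2E,8E,10E)-11-[(tert-butyldimethylsilyl)oxy]-3,7,7-trimethylundeca-2,8,10-trienoate
Product: 12 (2E,8E,10E)-11-[(tert-butyldimethylsilyl)oxy]-3,7,7-trimethylundeca-2,8,10-trien-1-ol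
Conditions: i-Bu2AlH (2.3 equiv), CH2Cl2, −78 °C; aq. KNaC4H4O6 (potassium sodium tartrate) work-up
Reagents that add atoms: none
Why: low-temperature 1,2-reduction of the conjugated ester by the aluminium hydride gives the allylic alcohol and leaves the silyl dienol ether intact as long as the work-up stays neutral.

Step 7
Reactants: 12 (2E,8E,10E)-11-[(tert-butyldimethylsilyl)oxy]-3,7,7-trimethylundeca-2,8,10-trien-1-ol
Product: 13 (2E,8E,10E)-11-[(tert-butyldimethylsilyl)oxy]-3,7,7-trimethylundeca-2,8,10-trienal
Conditions: activated MnO2, CH2Cl2, rt; filtered and used at once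
Reagents that add atoms: none
Why: allylic oxidation with MnO2 is neutral, selective for the allylic alcohol, keeps the 2E geometry and spares the acid-sensitive silyl dienol ether.

Step 8
Reactants: 13 (2E,8E,10E)-11-[(tert-butyldimethylsilyl)oxy]-3,7,7-trimethylundeca-2,8,10-trienal
Product: 14 (1R,2S,4aS,8aS)-2-[(tert-butyldimethylsilyl)oxy]-5,5,8a-trimethyl-1,2,4a,5,6,7,8,8a-octahydronaphthalene-1-carbaldehyde (8β-silyloxy, 9β-formyl, 10β-methyl, 5α-H, C6=C7)
Conditions: o-tolyl-CBS oxazaborolidine (0.24 equiv, the enantiomer that gives the 1R,2S,4aS,8aS cycloadduct) protonated with Tf2NH (0.20 equiv), CH2Cl2, 4 Å molecular sieves, −78 → −40 °C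
Reagents that add atoms: none
Why: Proposed new method: the oxazaborolidinium binds the formyl oxygen of the s-trans enal and lowers its LUMO, and the electron-rich 1-silyloxydiene then bonds through C5 to C10 and closes C8–C9, either in one asynchronous step or as a Mukaiyama–Michael addition followed by aldol-type closure of the boron enolate onto the C8 silyloxocarbenium ion; the closest known reaction type is the oxazaborolidinium- or iminium-catalysed intramolecular Diels–Alder reaction of 2,8,10-trienals to trans-fused octalins, which has not been shown with a β,β-disubstituted enal that creates a quaternary centre. Ring A closes as the six-membered tether ring through the C5–C10 bond (6-exo with respect to the C9=C10 acceptor), and ring B closes as the six-membered cycloadduct ring through C5–C10 and C8–C9. C10 and C9 are set by the catalyst, which leaves only the C9 Si/C10 Re face open, together with suprafacial addition to the E enal, which keeps the formyl carbon C11 cis to the C10 methyl; C5 follows from the endo transition state of the E diene (formyl under the diene, tether anti), which gives the trans ring fusion; C8 follows from the E enol ether in the same endo arrangement (silyloxy cis to formyl) and is removed later. The step needs enantiofacial selectivity, endo selectivity and C5-to-C10 regiochemistry: the regiochemistry is fixed by the four-carbon tether and matches the polarisation of both partners (largest diene HOMO coefficient at C5, largest enal LUMO coefficient at C10), the E,E geometry of 13 and Lewis-acid activation favour the endo mode, and the aprotic low-temperature catalyst spares the silyl dienol ether.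

Step 9
Reactants: 14 (1R,2S,4aS,8aS)-2-[(tert-butyldimethylsilyl)oxy]-5,5,8a-trimethyl-1,2,4a,5,6,7,8,8a-octahydronaphthalene-1-carbaldehyde
Product: 15 (1R,2S,4aS,8aS)-2-[(tert-butyldimethylsilyl)oxy]-5,5,8a-trimethyldecahydronaphthalene-1-carbaldehyde
Conditions: H2 (1 atm), 5% Pt on carbon, EtOAc, rt
Reagents that add atoms: none
Why: catalytic hydrogenation saturates the cis-disubstituted C6=C7 bond, the only alkene present, without creating a stereocentre; platinum is preferred to palladium to limit double-bond migration towards the allylic silyl ether, and the hindered aldehyde survives.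

Step 10
Reactants: 15 (1R,2S,4aS,8aS)-2-[(tert-butyldimethylsilyl)oxy]-5,5,8a-trimethyldecahydronaphthalene-1-carbaldehyde
Product: 16 8β-[(tert-butyldimethylsilyl)oxy]-12-methoxy-13,14,15,16,17-pentanorlabd-11-ene (methyl enol ether; both geometries form, E drawn)
Conditions: Ph3P(CH2OMe)Cl, KN(SiMe3)2, THF, 0 °C; then 15, −78 → 0 °C
Reagents that add atoms: (methoxymethyl)triphenylphosphonium chloride, [Cl-].COC[P+](c1ccccc1)(c1ccccc1)c1ccccc1
Why: Wittig methoxymethylenation, the standard one-carbon homologation of an aldehyde, adds C12; β-silyloxy aldehydes tolerate non-stabilised ylides at low temperature and both enol ether geometries converge in step 11.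

Step 11
Reactants: 16 8β-[(tert-butyldimethylsilyl)oxy]-12-methoxy-13,14,15,16,17-pentanorlabd-11-ene
Product: 17 8β-[(tert-butyldimethylsilyl)oxy]-12,12-dimethoxy-13,14,15,16,17-pentanorlabdane
Conditions: pyridinium p-toluenesulfonate (0.1 equiv), MeOH, rt
Reagents that add atoms: methanol, CO
Why: acid-catalysed addition of methanol to the enol ether (acetalisation) makes C11 a saturated methylene before the C8 ketone is formed, and the hindered secondary silyl ether survives the weak acid.

Step 12
Reactants: 17 8β-[(tert-butyldimethylsilyl)oxy]-12,12-dimethoxy-13,14,15,16,17-pentanorlabdane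
Product: 18 12,12-dimethoxy-13,14,15,16,17-pentanorlabdan-8β-ol
Conditions: Bu4NF, THF, 50 °C; chromatography on Et3N-deactivated silica
Reagents that add atoms: none
Why: fluoride-induced desilylation under basic conditions leaves the acetal untouched; acid is avoided from here to step 13 because the free 8β-hydroxyl could close onto C12 to a cyclic acetal.

Step 13
Reactants: 18 12,12-dimethoxy-13,14,15,16,17-pentanorlabdan-8β-ol
Product: 19 12,12-dimethoxy-13,14,15,16,17-pentanorlabdan-8-one
Conditions: Pr4N[RuO4] (5 mol %), N-methylmorpholine N-oxide, 4 Å molecular sieves, CH2Cl2, rt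
Reagents that add atoms: none
Why: perruthenate-catalysed (Ley–Griffith) oxidation of the axial secondary alcohol under neutral conditions gives the C8 ketone and removes the temporary C8 stereocentre.

Step 14
Reactants: 19 12,12-dimethoxy-13,14,15,16,17-pentanorlabdan-8-one
Product: 20 12,12-dimethoxy-13,14,15,16-tetranorlabd-8(17)-ene
Conditions: Ph3PCH3Br, KOt-Bu, toluene, 90 °C
Reagents that add atoms: methyltriphenylphosphonium bromide, [Br-].C[P+](c1ccccc1)(c1ccccc1)c1ccccc1
Why: Wittig methylenation of 8-oxo decalins of this kind is well precedented, and any enolisation towards C9 re-protonates to the more stable equatorial 9β side chain, so the C9 configuration is kept.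

Step 15
Reactants: 20 12,12-dimethoxy-13,14,15,16-tetranorlabd-8(17)-ene
Product: 21 13,14,15,16-tetranorlabd-8(17)-en-12-al, that is 2-[(1S,4aS,8aS)-5,5,8a-trimethyl-2-methylidenedecahydronaphthalen-1-yl]acetaldehyde
Conditions: pyridinium p-toluenesulfonate (0.3 equiv), acetone/H2O 9:1, 55 °C
Reagents that add atoms: water, O
Why: mild acid-catalysed acetal hydrolysis releases the C12 aldehyde, and the weak acid does not isomerise the exocyclic alkene.

Step 16
Reactants: 22 (R)-3-hydroxy-γ-butyrolactone, that is (4R)-4-hydroxyoxolan-2-one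
Product: 23 (4R)-4-[(tert-butyldimethylsilyl)oxy]oxolan-2-one
Conditions: TBSCl, imidazole, DMF, rt
Reagents that add atoms: tert-butyldimethylsilyl chloride, CC(C)(C)[Si](C)(C)Cl
Why: standard silylation of the secondary alcohol; the C14 stereocentre is carried over unchanged from the commercial (R)-lactone.

Step 17
Reactants: 21 13,14,15,16-tetranorlabd-8(17)-en-12-al; 23 (4R)-4-[(tert-butyldimethylsilyl)oxy]oxolan-2-one
Product: 25 (14R)-14-[(tert-butyldimethylsilyl)oxy]-12-hydroxylabd-8(17)-en-16,15-olide (13,14-trans; both C12 epimers), via lithium enolate 24 (not isolated)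
Conditions: 23, LiN(i-Pr)2 (1.1 equiv), THF, −78 °C; then 21, −78 °C; AcOH quench at −78 °C
Reagents that add atoms: none
Why: lithium enolate aldol addition at −78 °C, where the β-silyloxy enolate does not yet eliminate; the enolate is attacked anti to the silyloxy group (13,14-trans), and the new C12 and C13 centres are both removed in step 18.

Step 18
Reactants: 25 (14R)-14-[(tert-butyldimethylsilyl)oxy]-12-hydroxylabd-8(17)-en-16,15-olide
Product: 27 (12E,14R)-14-[(tert-butyldimethylsilyl)oxy]labda-8(17),12-dien-16,15-olide, via C12 mesylate 26 (not isolated)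
Conditions: MsCl, Et3N, CH2Cl2, 0 °C; then DBU, 0 °C → rt
Reagents that add atoms: none
Why: mesylation followed by base-induced E1cB elimination (aldol condensation) gives the conjugated alkylidene lactone, expected mainly as the E isomer with the vinylic hydrogen syn to the lactone carbonyl, and C14 is not touched.

Step 19
Reactants: 27 (12E,14R)-14-[(tert-butyldimethylsilyl)oxy]labda-8(17),12-dien-16,15-olide
Product: 28 (12E,14R)-14-hydroxylabda-8(17),12-dien-16,15-olide
Conditions: HF·pyridine, THF, 0 °C → rt
Reagents that add atoms: none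
Why: desilylation with buffered hydrogen fluoride avoids base, so the allylic C14 oxygen is not eliminated and the exocyclic alkene is not isomerised.

Step 20
Reactants: 29 triethyl phosphonoacetate; 30 2-bromo-1,1-dimethoxyethane
Product: 32 ethyl 2-(diethoxyphosphoryl)-4,4-dimethoxybutanoate (racemic), via sodium phosphonoacetate 31 (not isolated)
Conditions: 29, NaH, DMF, 0 °C → rt; then 30, NaI (10 mol %), 90 °C
Reagents that add atoms: none
Why: SN2 C-alkylation of the stabilised phosphonoacetate anion by the primary bromo acetal under iodide catalysis is a standard route to α-substituted phosphonoacetates, and the racemic new centre disappears in step 21.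

Step 21
Reactants: 21 13,14,15,16-tetranorlabd-8(17)-en-12-al; 32 ethyl 2-(diethoxyphosphoryl)-4,4-dimethoxybutanoate
Product: 34 ethyl (12E)-15,15-dimethoxylabda-8(17),12-dien-16-oate, via sodium phosphonate anion 33 (not isolated)
Conditions: 32, NaH, THF, 0 °C; then 21, 0 °C → rt
Reagents that add atoms: none
Why: Horner–Wadsworth–Emmons olefination of an α-substituted phosphonoacetate with an α-unbranched aldehyde gives the trisubstituted acrylate with the aldehyde residue trans to the ester (12E) under thermodynamic control of the oxaphosphetane.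

Step 22
Reactants: 34 ethyl (12E)-15,15-dimethoxylabda-8(17),12-dien-16-oate
Product: 35 (12E)-15,15-dimethoxylabda-8(17),12-dien-16-oic acid
Conditions: LiOH·H2O, THF/MeOH/H2O, 45 °C; then AcOH to pH 5
Reagents that add atoms: lithium hydroxide, [Li+].[OH-]
Why: saponification of the conjugated ethyl ester by hydroxide leaves acetal and alkenes untouched, and acidification with acetic acid is too mild to hydrolyse the acetal.

Step 23
Reactants: 28 (12E,14R)-14-hydroxylabda-8(17),12-dien-16,15-olide; 35 (12E)-15,15-dimethoxylabda-8(17),12-dien-16-oic acid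
Product: 37 (12E,14R)-16-oxo-15,16-epoxylabda-8(17),12-dien-14-yl (12E)-15,15-dimethoxylabda-8(17),12-dien-16-oate (dimethyl acetal of the target), via Yamaguchi mixed anhydride 36 (not isolated)
Conditions: 35, 2,4,6-trichlorobenzoyl chloride, Et3N, toluene, rt; then 28, DMAP, rt
Reagents that add atoms: none
Why: Yamaguchi esterification activates the hindered α-branched acid as a mixed anhydride that the secondary allylic alcohol attacks under acyl-transfer catalysis, with retention at C14 because the C14–O bond is not broken.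

Step 24
Reactants: 37 (12E,14R)-16-oxo-15,16-epoxylabda-8(17),12-dien-14-yl (12E)-15,15-dimethoxylabda-8(17),12-dien-16-oate
Product: 38 CNP0274315.1, (12E,14R)-16-oxo-15,16-epoxylabda-8(17),12-dien-14-yl (12E)-15-oxolabda-8(17),12-dien-16-oate
Conditions: 10% aq. oxalic acid on silica gel, CH2Cl2, rt
Reagents that add atoms: water, O
Why: mild heterogeneous acetal hydrolysis releases the C15 aldehyde last, when nothing remains that has to be done in its presence, and esters, lactone and exocyclic alkenes tolerate wet oxalic acid on silica.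

**Compound list**

1 | 2,2-dimethylpent-4-enal | C=CCC(C)(C)C=O | starting material
2 | [2-(1,3-dioxolan-2-yl)ethyl]triphenylphosphonium bromide | [Br-].C1COC(O1)CC[P+](c1ccccc1)(c1ccccc1)c1ccccc1 | starting material
3 | 2-[2-(triphenyl-λ5-phosphanylidene)ethyl]-1,3-dioxolane (ylide of 2, not isolated) | C1COC(O1)CC=P(c1ccccc1)(c1ccccc1)c1ccccc1 | intermediate
4 | 2-[(2Z)-4,4-dimethylhepta-2,6-dien-1-yl]-1,3-dioxolane | C=CCC(C)(C)/C=C\CC1OCCO1 | intermediate
5 | ethyl acetoacetate | CCOC(=O)CC(C)=O | starting material
6 | ethyl (2E)-3-{[(trifluoromethyl)sulfonyl]oxy}but-2-enoate | CCOC(=O)/C=C(\C)OS(=O)(=O)C(F)(F)F | intermediate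
7 | 9-[(5Z)-7-(1,3-dioxolan-2-yl)-4,4-dimethylhept-5-en-1-yl]-9-borabicyclo[3.3.1]nonane (not isolated) | C1COC(O1)C/C=C\C(C)(C)CCCB1C2CCCC1CCC2 | intermediate
8 | ethyl (2E,8Z)-10-(1,3-dioxolan-2-yl)-3,7,7-trimethyldeca-2,8-dienoate | CCOC(=O)/C=C(\C)CCCC(C)(C)/C=C\CC1OCCO1 | intermediate
9 | ethyl (2E,8Z)-3,7,7-trimethyl-11-oxoundeca-2,8-dienoate (not isolated) | CCOC(=O)/C=C(\C)CCCC(C)(C)/C=C\CC=O | intermediate
10 | ethyl (2E,9E)-3,7,7-trimethyl-11-oxoundeca-2,9-dienoate | CCOC(=O)/C=C(\C)CCCC(C)(C)C/C=C/C=O | intermediate
11 | ethyl (2E,8E,10E)-11-[(tert-butyldimethylsilyl)oxy]-3,7,7-trimethylundeca-2,8,10-trienoate | CCOC(=O)/C=C(\C)CCCC(C)(C)/C=C/C=C/O[Si](C)(C)C(C)(C)C | intermediate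
12 | (2E,8E,10E)-11-[(tert-butyldimethylsilyl)oxy]-3,7,7-trimethylundeca-2,8,10-trien-1-ol | OC/C=C(\C)CCCC(C)(C)/C=C/C=C/O[Si](C)(C)C(C)(C)C | intermediate
13 | (2E,8E,10E)-11-[(tert-butyldimethylsilyl)oxy]-3,7,7-trimethylundeca-2,8,10-trienal | O=C/C=C(\C)CCCC(C)(C)/C=C/C=C/O[Si](C)(C)C(C)(C)C | intermediate
14 | (1R,2S,4aS,8aS)-2-[(tert-butyldimethylsilyl)oxy]-5,5,8a-trimethyl-1,2,4a,5,6,7,8,8a-octahydronaphthalene-1-carbaldehyde | O=C[C@H]1[C@@H](O[Si](C)(C)C(C)(C)C)C=C[C@H]2C(C)(C)CCC[C@]12C | intermediate
15 | (1R,2S,4aS,8aS)-2-[(tert-butyldimethylsilyl)oxy]-5,5,8a-trimethyldecahydronaphthalene-1-carbaldehyde | O=C[C@H]1[C@@H](O[Si](C)(C)C(C)(C)C)CC[C@H]2C(C)(C)CCC[C@]12C | intermediate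
16 | 8β-[(tert-butyldimethylsilyl)oxy]-12-methoxy-13,14,15,16,17-pentanorlabd-11-ene (E drawn, both geometries form) | CO/C=C/[C@H]1[C@@H](O[Si](C)(C)C(C)(C)C)CC[C@H]2C(C)(C)CCC[C@]12C | intermediate
17 | 8β-[(tert-butyldimethylsilyl)oxy]-12,12-dimethoxy-13,14,15,16,17-pentanorlabdane | COC(OC)C[C@H]1[C@@H](O[Si](C)(C)C(C)(C)C)CC[C@H]2C(C)(C)CCC[C@]12C | intermediate
18 | 12,12-dimethoxy-13,14,15,16,17-pentanorlabdan-8β-ol | COC(OC)C[C@H]1[C@@H](O)CC[C@H]2C(C)(C)CCC[C@]12C | intermediate
19 | 12,12-dimethoxy-13,14,15,16,17-pentanorlabdan-8-one | COC(OC)C[C@H]1C(=O)CC[C@H]2C(C)(C)CCC[C@]12C | intermediate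
20 | 12,12-dimethoxy-13,14,15,16-tetranorlabd-8(17)-ene | COC(OC)C[C@H]1C(=C)CC[C@H]2C(C)(C)CCC[C@]12C | intermediate
21 | 13,14,15,16-tetranorlabd-8(17)-en-12-al | O=CC[C@H]1C(=C)CC[C@H]2C(C)(C)CCC[C@]12C | intermediate
22 | (R)-3-hydroxy-γ-butyrolactone | O[C@H]1COC(=O)C1 | starting material
23 | (4R)-4-[(tert-butyldimethylsilyl)oxy]oxolan-2-one | CC(C)(C)[Si](C)(C)O[C@H]1COC(=O)C1 | intermediate
24 | lithium enolate of 23 (not isolated) | CC(C)(C)[Si](C)(C)O[C@H]1COC(O[Li])=C1 | intermediate
25 | (14R)-14-[(tert-butyldimethylsilyl)oxy]-12-hydroxylabd-8(17)-en-16,15-olide (13,14-trans, C12 epimers) | CC(C)(C)[Si](C)(C)O[C@H]1COC(=O)[C@@H]1C(O)C[C@H]1C(=C)CC[C@H]2C(C)(C)CCC[C@]12C | intermediate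
26 | 12-methanesulfonate of 25 (not isolated) | CC(C)(C)[Si](C)(C)O[C@H]1COC(=O)[C@@H]1C(OS(C)(=O)=O)C[C@H]1C(=C)CC[C@H]2C(C)(C)CCC[C@]12C | intermediate
27 | (12E,14R)-14-[(tert-butyldimethylsilyl)oxy]labda-8(17),12-dien-16,15-olide | CC(C)(C)[Si](C)(C)O[C@H]1COC(=O)/C1=C/C[C@H]1C(=C)CC[C@H]2C(C)(C)CCC[C@]12C | intermediate
28 | (12E,14R)-14-hydroxylabda-8(17),12-dien-16,15-olide | O[C@H]1COC(=O)/C1=C/C[C@H]1C(=C)CC[C@H]2C(C)(C)CCC[C@]12C | intermediate
29 | triethyl phosphonoacetate | CCOC(=O)CP(=O)(OCC)OCC | starting material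
30 | 2-bromo-1,1-dimethoxyethane | COC(CBr)OC | starting material
31 | sodium salt of 29 (not isolated) | [Na+].CCOC(=O)[CH-]P(=O)(OCC)OCC | intermediate
32 | ethyl 2-(diethoxyphosphoryl)-4,4-dimethoxybutanoate (racemic) | CCOC(=O)C(CC(OC)OC)P(=O)(OCC)OCC | intermediate
33 | sodium salt of 32 (not isolated) | [Na+].CCOC(=O)[C-](CC(OC)OC)P(=O)(OCC)OCC | intermediate
34 | ethyl (12E)-15,15-dimethoxylabda-8(17),12-dien-16-oate | CCOC(=O)/C(CC(OC)OC)=C/C[C@H]1C(=C)CC[C@H]2C(C)(C)CCC[C@]12C | intermediate
35 | (12E)-15,15-dimethoxylabda-8(17),12-dien-16-oic acid | OC(=O)/C(CC(OC)OC)=C/C[C@H]1C(=C)CC[C@H]2C(C)(C)CCC[C@]12C | intermediate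
36 | mixed anhydride of 35 and 2,4,6-trichlorobenzoic acid (not isolated) | O=C(OC(=O)/C(CC(OC)OC)=C/C[C@H]1C(=C)CC[C@H]2C(C)(C)CCC[C@]12C)c1c(Cl)cc(Cl)cc1Cl | intermediate
37 | (12E,14R)-16-oxo-15,16-epoxylabda-8(17),12-dien-14-yl (12E)-15,15-dimethoxylabda-8(17),12-dien-16-oate | C=C1CC[C@H]2C(C)(C)CCC[C@]2(C)[C@H]1C/C=C(\CC(OC)OC)C(=O)O[C@H]1COC(=O)/C1=C/C[C@H]1C(=C)CC[C@H]2C(C)(C)CCC[C@]12C | intermediate
38 | CNP0274315.1 | C=C1CC[C@H]2C(C)(C)CCC[C@]2(C)[C@H]1C/C=C(\CC=O)C(=O)O[C@H]1COC(=O)/C1=C/C[C@H]1C(=C)CC[C@H]2C(C)(C)CCC[C@]12C | target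

**Step count**

Total step count: 24.
Longest linear sequence: 19 steps (1, 3–15, 17–19, 23, 24).

**Steps most likely to fail**

Step 8. The catalysed cycloaddition may show insufficient enantiofacial or endo selectivity, because the enal is β,β-disubstituted and the axial C4 methyl meets the C10 methyl in the trans-fused transition state. The Lewis acid may also desilylate the dienol ether before ring closure. The fallback uses known chemistry, sets out from 13 and comes back at 14. Trienal 13 would be cyclised without asymmetric induction by Me2AlCl in CH2Cl2 at −78 °C, a Lewis-acid-promoted intramolecular Diels–Alder reaction of a trienal, to the racemic cycloadduct F1. Reduction with NaBH4 would give the racemic C11 alcohol F2, which would be esterified (DCC, DMAP) with (R)-2-methoxy-2-phenylacetic acid. The diastereomeric esters would be separated by chromatography or crystallisation, and the ester of the natural series, the methoxyphenylacetate F3, would be cleaved with K2CO3 in methanol to the single-enantiomer alcohol F4. Oxidation of F4 with Dess–Martin periodinane gives 14.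

Step 18. The elimination may give a mixture of alkene geometries, and the enolate formed on the way may expel the C14 silyloxy group instead of the mesylate. The fallback sets out from 23 (with aldehyde 21 as partner) and comes back at 27. Lactone 23 would be converted into the α-phosphono lactone F5 with LiN(i-Pr)2 and diethyl chlorophosphate, followed by a second equivalent of LiN(i-Pr)2 for the phosphate-to-phosphonate shift. F5 would then be condensed with 21 in a Horner–Wadsworth–Emmons olefination (KN(SiMe3)2, 18-crown-6, THF, −78 °C → rt). This forms C12=C13 directly from a stabilised anion, without a β-mesyloxy lactone, and gives 27.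

Step 23. Acylation of the secondary allylic alcohol by the hindered α-branched acid may be slow enough for base-induced loss of the activated C14 oxygen (elimination towards C11) to compete. The fallback reverses the order of bond formation, sets out from 32 and 28 and comes back at 37. Phosphonate 32 would be saponified (NaOH, aqueous ethanol) to the phosphono acid F6. F6 would be coupled with 28 by DCC alone, which is fast for phosphonoacetic acids, to the phosphonoacetate ester F7. The 12E alkene of the acid half would then be made last by a Masamune–Roush olefination of F7 with aldehyde 21 (LiCl, i-Pr2NEt, MeCN), giving 37.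

**Further compounds**

F1 | step 8 | racemic 8β-[(tert-butyldimethylsilyl)oxy]-12-nordrim-6-en-11-al (racemate of 14) | O=C[C@H]1[C@@H](O[Si](C)(C)C(C)(C)C)C=C[C@H]2C(C)(C)CCC[C@]12C.O=C[C@@H]1[C@H](O[Si](C)(C)C(C)(C)C)C=C[C@@H]2C(C)(C)CCC[C@@]12C
F2 | step 8 | racemic 8β-[(tert-butyldimethylsilyl)oxy]-12-nordrim-6-en-11-ol | OC[C@H]1[C@@H](O[Si](C)(C)C(C)(C)C)C=C[C@H]2C(C)(C)CCC[C@]12C.OC[C@@H]1[C@H](O[Si](C)(C)C(C)(C)C)C=C[C@@H]2C(C)(C)CCC[C@@]12C
F3 | step 8 | 8β-[(tert-butyldimethylsilyl)oxy]-12-nordrim-6-en-11-yl (2R)-2-methoxy-2-phenylacetate (decalin configured as in 14) | CO[C@@H](C(=O)OC[C@H]1[C@@H](O[Si](C)(C)C(C)(C)C)C=C[C@H]2C(C)(C)CCC[C@]12C)c1ccccc1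
F4 | step 8 | 8β-[(tert-butyldimethylsilyl)oxy]-12-nordrim-6-en-11-ol (single enantiomer, configured as in 14) | OC[C@H]1[C@@H](O[Si](C)(C)C(C)(C)C)C=C[C@H]2C(C)(C)CCC[C@]12C
F5 | step 18 | diethyl {(4S)-4-[(tert-butyldimethylsilyl)oxy]-2-oxooxolan-3-yl}phosphonate (C3 epimers) | CC(C)(C)[Si](C)(C)O[C@H]1COC(=O)C1P(=O)(OCC)OCC
F6 | step 23 | 2-(diethoxyphosphoryl)-4,4-dimethoxybutanoic acid (racemic) | OC(=O)C(CC(OC)OC)P(=O)(OCC)OCC
F7 | step 23 | (12E,14R)-16-oxo-15,16-epoxylabda-8(17),12-dien-14-yl 2-(diethoxyphosphoryl)-4,4-dimethoxybutanoate (epimers at the phosphonate carbon) | CCOP(=O)(OCC)C(CC(OC)OC)C(=O)O[C@H]1COC(=O)/C1=C/C[C@H]1C(=C)CC[C@H]2C(C)(C)CCC[C@]12C
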